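Everything rests on cutting the bond between C3 of the pyrrole ring and C1' of the unbranched henicosyl chain. Two features are exploited. The C21 chain is one carbon shorter than inexpensive docosanoic acid, whose carboxyl carbon can be discarded. C3 lies next to the C2 ester, so a halogen there sits on an electron-poor carbon that nickel attacks readily. A reductive nickel-catalysed union of two electrophiles forges C3–C1' and expels CO2 in a single operation, so no waxy organometallic has to be made. The precursors are the N-Boc derivative of methyl 3-bromopyrrole-2-carboxylate and the N-hydroxyphthalimide ester of docosanoic acid, each one step from a commercial compound. Boc methanolysis then releases the target.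

Key step: step 3

Remark: the target has no stereocentre and no alkene, so no stereocontrol is needed. Compound 1 is taken to be a catalogue item.

Step 1
Reactants: 1 methyl 3-bromo-1H-pyrrole-2-carboxylate
Product: 2 1-tert-butyl 2-methyl 3-bromo-1H-pyrrole-1,2-dicarboxylate
Conditions: Boc2O (1.2 equiv), DMAP (10 mol %), MeCN, 23 °C
Reagents that add atoms: di-tert-butyl dicarbonate (Boc2O), CC(C)(C)OC(=O)OC(=O)OC(C)(C)C
Why: DMAP-catalysed N-tert-butoxycarbonylation of an acidic, ester-flanked pyrrole N–H is routine, is driven by gas evolution, and leaves the C–Br bond and the methyl ester untouched.

Step 2
Reactants: 3 docosanoic acid; 4 N-hydroxyphthalimide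
Product: 5 1,3-dioxoisoindolin-2-yl docosanoate
Conditions: DIC (1.1 equiv), DMAP (10 mol %), CH2Cl2/THF, 30 °C
Reagents that add atoms: none
Why: Steglich-type carbodiimide esterification activates the acid for capture by the acidic N–OH of 4, and the saturated chain offers no competing functionality.

Step 3
Reactants: 2 1-tert-butyl 2-methyl 3-bromo-1H-pyrrole-1,2-dicarboxylate; 5 1,3-dioxoisoindolin-2-yl docosanoate
Product: 6 1-tert-butyl 2-methyl 3-henicosyl-1H-pyrrole-1,2-dicarboxylate
Conditions: NiBr2(dme) (10 mol %), dtbbpy (12 mol %), Zn dust (3 equiv), NaI (25 mol %), DMA/THF, 30 °C; 5 (1.5 equiv) in THF added over 4 h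
Reagents that add atoms: none
Why: Zinc reduces the dtbbpy-bound nickel dibromide to zerovalent nickel, which inserts into the C3–Br bond of 2, a bond polarised by the adjacent C2 ester and by the N-Boc group. Single-electron transfer from low-valent nickel or zinc to the phthalimide unit of 5 breaks its N–O bond, and loss of CO2 leaves the primary henicosyl radical. The radical adds to the pyrrolyl divalent nickel bromide, the trivalent nickel species so formed collapses by reductive elimination to the C3–C1' bond, and zinc returns the monovalent nickel halide to the cycle. This is the known nickel-catalysed decarboxylative reductive (cross-electrophile) coupling of redox-active esters with aryl and heteroaryl halides; no ring is closed and no stereocentre is created. The step needs cross-selectivity over bipyrrole formation, chain dimerisation and chain reduction, which comes from the two partners being activated by different elementary steps and is reinforced by feeding an excess of 5 slowly, so that radical supply matches the slower insertion into a bromide. Regiochemistry is dictated by the single halogen, and the Boc group removes the acidic N–H that would otherwise protonate the aryl nickel species or bind the metal.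

Step 4
Reactants: 6 1-tert-butyl 2-methyl 3-henicosyl-1H-pyrrole-1,2-dicarboxylate
Product: 7 methyl 3-henicosyl-1H-pyrrole-2-carboxylate
Conditions: K2CO3 (20 mol %), MeOH/THF 1:1, 23–40 °C
Reagents that add atoms: none
Why: Base-catalysed methanolysis (nucleophilic acyl transfer) of the N-acylpyrrole-type carbamate should be fast because the ester-stabilised pyrrolide is a good leaving group, while methoxide exchange at the methyl ester is degenerate.

Compound list
1 | methyl 3-bromo-1H-pyrrole-2-carboxylate | COC(=O)c1[nH]ccc1Br | starting material
2 | 1-tert-butyl 2-methyl 3-bromo-1H-pyrrole-1,2-dicarboxylate | COC(=O)c1c(Br)ccn1C(=O)OC(C)(C)C | intermediate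
3 | docosanoic (behenic) acid | CCCCCCCCCCCCCCCCCCCCCC(=O)O | starting material
4 | N-hydroxyphthalimide | ON1C(=O)c2ccccc2C1=O | starting material
5 | 1,3-dioxoisoindolin-2-yl docosanoate | CCCCCCCCCCCCCCCCCCCCCC(=O)ON1C(=O)c2ccccc2C1=O | intermediate
6 | 1-tert-butyl 2-methyl 3-henicosyl-1H-pyrrole-1,2-dicarboxylate | CCCCCCCCCCCCCCCCCCCCCc1ccn(C(=O)OC(C)(C)C)c1C(=O)OC | intermediate
7 | methyl 3-henicosyl-1H-pyrrole-2-carboxylate | CCCCCCCCCCCCCCCCCCCCCc1cc[nH]c1C(=O)OC | target

Total step count: 4
Longest linear sequence: 3 steps (1 → 2 → 6 → 7, or 3 → 5 → 6 → 7)

Steps most likely to fail

Step 3.
- **Risk:** Radical generation may outrun oxidative addition. The active ester would then be spent on reduction and dimerisation, while the bromide is left behind or hydrodehalogenated. Attack of the released phthalimide anion on the carbamate could also strip the nitrogen protection too early.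
- **Fallback (sets out from 3, comes back at 6):** The chain is turned into a preformed nucleophile and joined by a two-electron Negishi coupling instead of a radical process. Hunsdiecker-type iododecarboxylation of 3 (PhI(OAc)2, I2, visible light, cyclohexane, reflux) should give 1-iodohenicosane F1. LiCl-assisted insertion of zinc dust in THF at 40 °C should give henicosylzinc iodide F2. Coupling of F2 with bromide 2 under Pd(OAc)2/SPhos in THF at 23–50 °C should give 6. The methyl ester and the carbamate tolerate alkylzinc halides.

Step 2.
- **Risk:** Activation may be slow because the acid dissolves poorly. O-to-N acyl migration in the carbodiimide adduct and hydrolysis of the active ester on silica could erode the material.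
- **Fallback (sets out from 3, comes back at 5):** The acid is activated as a discrete acyl halide. Oxalyl chloride with catalytic DMF in warm CH2Cl2 should give docosanoyl chloride F3. After evaporation, F3 is treated with 4 and Et3N in CH2Cl2 at 0 to 23 °C, and 5 is purified by crystallisation instead of chromatography.

Step 4.
- **Risk:** The reaction may stall because the waxy substrate precipitates from the methanolic medium. Adventitious water could saponify the methyl ester.
- **Fallback (sets out from 6, comes back at 7):** The carbamate is cleaved by acid-induced fragmentation instead of acyl transfer, using TFA/CH2Cl2 at 0 to 23 °C, in which 6 dissolves fully. The C2 ester deactivates the ring towards protonation and tert-butylation. This fallback makes no compound outside the list (entry F0).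

Further compounds
F1 | step 3 | 1-iodohenicosane | CCCCCCCCCCCCCCCCCCCCCI
F2 | step 3 | henicosylzinc iodide | CCCCCCCCCCCCCCCCCCCCC[Zn]I
F3 | step 2 | docosanoyl chloride | CCCCCCCCCCCCCCCCCCCCCC(=O)Cl
F0 | step 4 | none | none
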